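Each dihydropyran ring of the target (O1, C2 with its gem-dimethyl group, C3 and C4, fused to the arene at C4a/C8a) is disconnected into isobutylene and an ortho-quinone methide whose exocyclic methylene is C4 and whose carbonyl oxygen is the phenol oxygen para to the bridge. One thermal operation on the fully assembled bis-aryl heptane generates both quinone methides from a bis-Mannich base and closes both rings by hetero-Diels–Alder addition, forming four bonds. The precursor is 1,1-diaryl-6-methylheptane 7: each ring carries benzyl ethers on the two bridge-flanking oxygens, a free para hydroxyl and an ortho CH2NMe2 group. The (R)-2-methylbutanoyl groups are added last, at C8 and C8′.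

Key step: step 5

Remark on the structure: the target has two stereocentres, the α-carbons of the two acyl groups, and both are (R). The bridging methine carries two identical aryl groups and is not a stereocentre.

Remark on the design: the four bridge-flanking oxygens are carried as benzyl ethers, not acetal-type ethers. Benzyl ethers survive the acid-catalysed bridging and the thermolysis, and they are removed by neutral hydrogenolysis, which spares the acid-labile diarylmethine.

Assumption: 3,5-bis(benzyloxy)phenol, 6-methylheptanal, isobutylene and (R)-2-methylbutanoic acid are taken as commercial.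

Step 1
Reactants: 1 3,5-bis(benzyloxy)phenol
Product: 2 [3,5-bis(benzyloxy)phenoxy]triisopropylsilane
Conditions: TIPSCl (1.1 equiv), imidazole (2 equiv), DMF, rt
Reagents that add atoms: triisopropylsilyl chloride, CC(C)[Si](Cl)(C(C)C)C(C)C
Why: Imidazole-mediated O-silylation of an unhindered phenol; the bulky silyl ether masks the future para hydroxyl and shields both ring carbons next to it for step 2.

Step 2
Reactants: 2 [3,5-bis(benzyloxy)phenoxy]triisopropylsilane (2.1 equiv); 3 6-methylheptanal
Product: 5 1,1-bis[2,6-bis(benzyloxy)-4-(triisopropylsilyloxy)phenyl]-6-methylheptane, via monoaryl carbinol 4 (not isolated)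
Conditions: BF3·OEt2 (0.3 equiv), CH2Cl2, −20 °C to rt
Reagents that add atoms: none
Why: Acid-catalysed double Friedel–Crafts hydroxyalkylation–alkylation of a 1,3,5-trioxygenated arene, in which the activated aldehyde and then the benzylic cation from racemic carbinol 4 should attack the ring carbon para to the silyloxy group (between the two benzyloxy groups), because the carbons next to the bulky, weakly donating OSi(i-Pr)3 group are shielded and would give the more congested, reversibly formed isomer; the carbinol stereocentre disappears on ionisation.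

Step 3
Reactants: 5 1,1-bis[2,6-bis(benzyloxy)-4-(triisopropylsilyloxy)phenyl]-6-methylheptane
Product: 6 4,4′-(6-methylheptane-1,1-diyl)bis[3,5-bis(benzyloxy)phenol]
Conditions: TBAF (2.2 equiv), AcOH (2.2 equiv), THF, 0 °C
Reagents that add atoms: none
Why: Fluoride-induced desilylation of the aryl silyl ethers, buffered with acetic acid so that the electron-rich phenoxides are protonated at once, with the benzyl ethers inert.

Step 4
Reactants: 6 4,4′-(6-methylheptane-1,1-diyl)bis[3,5-bis(benzyloxy)phenol]
Product: 7 1,1-bis[2,6-bis(benzyloxy)-3-(dimethylaminomethyl)-4-hydroxyphenyl]-6-methylheptane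
Conditions: Me2N+=CH2 I− (2.1 equiv), CH2Cl2, 0 °C to rt; aq. NaHCO3 work-up
Reagents that add atoms: N,N-dimethylmethyleneiminium iodide, C=[N+](C)C.[I-]
Why: Phenolic Mannich reaction (ortho-aminomethylation) with a preformed iminium salt, in which the only free ring carbons are the two equivalent positions ortho to the hydroxyl and each ring should stop after one substitution because the product is held as its hydroiodide, whose ammonium group deactivates the ring until the bicarbonate work-up.

Step 5
Reactants: 7 1,1-bis[2,6-bis(benzyloxy)-3-(dimethylaminomethyl)-4-hydroxyphenyl]-6-methylheptane; 8 isobutylene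
Product: 10 6,6′-(6-methylheptane-1,1-diyl)bis[5,7-bis(benzyloxy)-2,2-dimethylchroman], via bis(ortho-quinone methide) 9 (not isolated)
Conditions: isobutylene (large excess, condensed), toluene, sealed steel autoclave, 170 °C
Reagents that add atoms: none
Why: At about 170 °C each ortho-hydroxybenzylamine of 7 should lose dimethylamine by a hydrogen-bonded 1,4-elimination to give an ortho-quinone methide whose exocyclic CH2 becomes C4 and whose carbonyl oxygen becomes O1, and isobutylene then adds across this C=C–C=O unit in a concerted, asynchronous inverse-electron-demand hetero-Diels–Alder reaction that forms C4–C3 and O1–C2 and restores the aromatic ring. The closest known reaction type is the thermal conversion of phenolic Mannich bases into 2,2-disubstituted chromans with 1,1-disubstituted alkenes. Each of the two dihydropyran rings is closed by this intermolecular [4+2] cycloaddition (4π oxadiene plus 2π alkene), not by an ionic cyclisation, and the two aryl units are expected to react one after the other, so that 9 is a formal description of both unmasked termini. No stereocentre is created, since C2 carries two methyl groups and the bridging CH joins two identical aryl groups. Two selectivities are needed: the ring oxygen must be the one para to the bridge, which is secured because it is the only free hydroxyl (both bridge-flanking oxygens are benzyl ethers), and that oxygen must bond to the disubstituted alkene carbon, which follows from the polarised transition state in which the CH2 terminus of isobutylene attacks the electrophilic methylene while positive charge builds at the tertiary carbon. The large excess of isobutylene should outcompete re-addition of dimethylamine and self-condensation of the quinone methide, and the cycloadduct has no free phenol and cannot react again.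

Step 6
Reactants: 10 6,6′-(6-methylheptane-1,1-diyl)bis[5,7-bis(benzyloxy)-2,2-dimethylchroman]
Product: 11 6,6′-(6-methylheptane-1,1-diyl)bis(2,2-dimethylchroman-5,7-diol)
Conditions: H2 (1 atm), 10% Pd/C, EtOAc–MeOH, rt; product kept under argon and used at once
Reagents that add atoms: none
Why: Catalytic hydrogenolysis of aryl benzyl ethers under neutral conditions, which leaves the chroman rings and the acid-sensitive diarylmethine untouched.

Step 7
Reactants: 12 (R)-2-methylbutanoic acid
Product: 13 (R)-2-methylbutanoyl chloride
Conditions: (COCl)2 (1.2 equiv), DMF (cat.), CH2Cl2, 0 °C to rt; solution used directly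
Reagents that add atoms: oxalyl chloride, O=C(Cl)C(Cl)=O
Why: Acid chloride formation through chloroiminium catalysis in the absence of any amine base, so that no ketene can form and the α-stereocentre should stay (R).

Step 8
Reactants: 11 6,6′-(6-methylheptane-1,1-diyl)bis(2,2-dimethylchroman-5,7-diol); 13 (R)-2-methylbutanoyl chloride (2.4 equiv)
Product: 14 (2R,2′R)-1,1′-[(6-methylheptane-1,1-diyl)bis(5,7-dihydroxy-2,2-dimethylchroman-6,8-diyl)]bis(2-methylbutan-1-one)
Conditions: AlCl3 (8 equiv), CH2Cl2–PhNO2, 0 °C to rt; ice-cold 1 M HCl quench
Reagents that add atoms: none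
Why: Friedel–Crafts C-acylation (with Fries-type O-to-C acyl transfer wherever O-acylation comes first) at C8 and C8′, the only unsubstituted ring carbon of each chroman-5,7-diol and one flanked by two oxygens; the acylium ion forms without touching the α-C–H bond and no base is present, so both (R) centres should be carried over unchanged.

Compound list
1 | 3,5-bis(benzyloxy)phenol | Oc1cc(OCc2ccccc2)cc(OCc2ccccc2)c1 | starting material
2 | [3,5-bis(benzyloxy)phenoxy]triisopropylsilane | CC(C)[Si](Oc1cc(OCc2ccccc2)cc(OCc2ccccc2)c1)(C(C)C)C(C)C | intermediate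
3 | 6-methylheptanal | CC(C)CCCCC=O | starting material
4 | 1-[2,6-bis(benzyloxy)-4-(triisopropylsilyloxy)phenyl]-6-methylheptan-1-ol (racemic, not isolated) | CC(C)CCCCC(O)c1c(OCc2ccccc2)cc(O[Si](C(C)C)(C(C)C)C(C)C)cc1OCc1ccccc1 | intermediate
5 | 1,1-bis[2,6-bis(benzyloxy)-4-(triisopropylsilyloxy)phenyl]-6-methylheptane | CC(C)CCCCC(c1c(OCc2ccccc2)cc(O[Si](C(C)C)(C(C)C)C(C)C)cc1OCc1ccccc1)c1c(OCc2ccccc2)cc(O[Si](C(C)C)(C(C)C)C(C)C)cc1OCc1ccccc1 | intermediate
6 | 4,4′-(6-methylheptane-1,1-diyl)bis[3,5-bis(benzyloxy)phenol] | CC(C)CCCCC(c1c(OCc2ccccc2)cc(O)cc1OCc1ccccc1)c1c(OCc2ccccc2)cc(O)cc1OCc1ccccc1 | intermediate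
7 | 1,1-bis[2,6-bis(benzyloxy)-3-(dimethylaminomethyl)-4-hydroxyphenyl]-6-methylheptane | CC(C)CCCCC(c1c(OCc2ccccc2)cc(O)c(CN(C)C)c1OCc1ccccc1)c1c(OCc2ccccc2)cc(O)c(CN(C)C)c1OCc1ccccc1 | intermediate
8 | isobutylene (2-methylpropene) | CC(C)=C | starting material
9 | 4,4′-(6-methylheptane-1,1-diyl)bis[3,5-bis(benzyloxy)-6-methylidenecyclohexa-2,4-dien-1-one], the bis(ortho-quinone methide) (not isolated) | CC(C)CCCCC(C1=C(OCc2ccccc2)C(=C)C(=O)C=C1OCc1ccccc1)C1=C(OCc2ccccc2)C(=C)C(=O)C=C1OCc1ccccc1 | intermediate
10 | 6,6′-(6-methylheptane-1,1-diyl)bis[5,7-bis(benzyloxy)-2,2-dimethylchroman] | CC(C)CCCCC(c1c(OCc2ccccc2)cc2OC(C)(C)CCc2c1OCc1ccccc1)c1c(OCc2ccccc2)cc2OC(C)(C)CCc2c1OCc1ccccc1 | intermediate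
11 | 6,6′-(6-methylheptane-1,1-diyl)bis(2,2-dimethylchroman-5,7-diol) | CC(C)CCCCC(c1c(O)cc2OC(C)(C)CCc2c1O)c1c(O)cc2OC(C)(C)CCc2c1O | intermediate
12 | (R)-2-methylbutanoic acid | CC[C@@H](C)C(=O)O | starting material
13 | (R)-2-methylbutanoyl chloride | CC[C@@H](C)C(=O)Cl | intermediate
14 | (2R,2′R)-1,1′-[(6-methylheptane-1,1-diyl)bis(5,7-dihydroxy-2,2-dimethylchroman-6,8-diyl)]bis(2-methylbutan-1-one) | CC[C@@H](C)C(=O)c1c(O)c(C(CCCCC(C)C)c2c(O)c3c(c(C(=O)[C@H](C)CC)c2O)OC(C)(C)CC3)c(O)c2c1OC(C)(C)CC2 | target

Total step count: 8. Longest linear sequence: 7 steps (steps 1 to 6 and step 8, from compound 1); step 7 is a one-step side branch.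

Steps most likely to fail

Step 5. The quinone methide may be recaptured by dimethylamine or consumed by self-condensation faster than it adds an unactivated, volatile alkene, and the liberated amine may slowly attack benzyl ethers at this temperature. The fallback builds the rings by a different, known construction and sets out from bis-phenol 6. Condensation with 3-methylbut-2-enal in pyridine at about 140 °C (ortho-aldol condensation, dehydration, oxa-6π electrocyclisation) should give 6,6′-(6-methylheptane-1,1-diyl)bis[5,7-bis(benzyloxy)-2,2-dimethyl-2H-chromene] F1. Hydrogenation over Pd/C then saturates both C3=C4 bonds and removes the four benzyl groups in the same operation, and the fallback comes back to the route at tetraol 11.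

Step 2. Electrophilic attack may occur at a ring carbon next to the silyloxy group in either arylation, which would bridge the rings through the wrong positions, and the aldehyde may undergo self-aldol condensation. The fallback sets out from aldehyde 3 and commercial phloroglucinol (benzene-1,3,5-triol, Oc1cc(O)cc(O)c1), whose three ring carbons are equivalent. With a large excess of the triol in dilute HCl/ethanol at rt, the 2:1 condensation should give 2,2′-(6-methylheptane-1,1-diyl)bis(benzene-1,3,5-triol) F2. TIPSCl (2 equiv) with imidazole at 0 °C should silylate only the two hydroxyls para to the bridge, since the other four are flanked by the bulky diarylmethine, to give 2,2′-(6-methylheptane-1,1-diyl)bis[5-(triisopropylsilyloxy)benzene-1,3-diol] F3. Benzylation of the four remaining hydroxyls (BnBr, Cs2CO3, DMF) brings the fallback back to the route at compound 5.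

Step 8. The diarylmethine bridge may be cut by acid-promoted retro-Friedel–Crafts cleavage, configuration at the α-carbon may erode under the Lewis acid, and acylation may stop at oxygen. The fallback sets out from the key-step product 10 and uses no Lewis acid. NBS (2 equiv, MeCN, 0 °C) should brominate the only free ring carbon of each chroman to give 6,6′-(6-methylheptane-1,1-diyl)bis[5,7-bis(benzyloxy)-8-bromo-2,2-dimethylchroman] F4. Bromine–lithium exchange (t-BuLi, THF, −78 °C) and addition to (R)-N-methoxy-N,2-dimethylbutanamide F5, made from acid 12 with N,O-dimethylhydroxylamine hydrochloride and a carbodiimide, should give (2R,2′R)-1,1′-[(6-methylheptane-1,1-diyl)bis(5,7-bis(benzyloxy)-2,2-dimethylchroman-6,8-diyl)]bis(2-methylbutan-1-one) F6 through the stable tetrahedral chelate, without touching the α-stereocentre. Hydrogenolysis of the four benzyl ethers (H2, Pd/C) brings the fallback back to the route at target 14.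

Further compounds
F1 | step 5 | 6,6′-(6-methylheptane-1,1-diyl)bis[5,7-bis(benzyloxy)-2,2-dimethyl-2H-chromene] | CC(C)CCCCC(c1c(OCc2ccccc2)cc2OC(C)(C)C=Cc2c1OCc1ccccc1)c1c(OCc2ccccc2)cc2OC(C)(C)C=Cc2c1OCc1ccccc1
F2 | step 2 | 2,2′-(6-methylheptane-1,1-diyl)bis(benzene-1,3,5-triol) | CC(C)CCCCC(c1c(O)cc(O)cc1O)c1c(O)cc(O)cc1O
F3 | step 2 | 2,2′-(6-methylheptane-1,1-diyl)bis[5-(triisopropylsilyloxy)benzene-1,3-diol] | CC(C)CCCCC(c1c(O)cc(O[Si](C(C)C)(C(C)C)C(C)C)cc1O)c1c(O)cc(O[Si](C(C)C)(C(C)C)C(C)C)cc1O
F4 | step 8 | 6,6′-(6-methylheptane-1,1-diyl)bis[5,7-bis(benzyloxy)-8-bromo-2,2-dimethylchroman] | CC(C)CCCCC(c1c(OCc2ccccc2)c(Br)c2OC(C)(C)CCc2c1OCc1ccccc1)c1c(OCc2ccccc2)c(Br)c2OC(C)(C)CCc2c1OCc1ccccc1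
F5 | step 8 | (R)-N-methoxy-N,2-dimethylbutanamide | CC[C@@H](C)C(=O)N(C)OC
F6 | step 8 | (2R,2′R)-1,1′-[(6-methylheptane-1,1-diyl)bis(5,7-bis(benzyloxy)-2,2-dimethylchroman-6,8-diyl)]bis(2-methylbutan-1-one) | CC[C@@H](C)C(=O)c1c(OCc4ccccc4)c(C(CCCCC(C)C)c2c(OCc4ccccc4)c3c(c(C(=O)[C@H](C)CC)c2OCc4ccccc4)OC(C)(C)CC3)c(OCc4ccccc4)c2c1OC(C)(C)CC2
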